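**Easy count.** I began with the solid reagent. I took it to give one coupling partner per substrate, and the flask holds twice what the two substrates need, so a fair error in it left the ending unchanged.

| flask | left-handed substrate | right-handed substrate | solid reagent | free catalyst | racemization catalyst | impurity | remark | time |
|---|---|---|---|---|---|---|---|---|
| south | 0.20 M | 0.20 M | 0.80 M | 10 mM | 1 mM (in portions, 4) | 1.5 mM | run made earlier; portions every 40 s |  |
| south-east | 0.20 M | 0.20 M | 0.80 M | 10 mM | 1 mM (in portions, 4) | 2.4 mM | run made earlier; portions every 40 s |  |
| south-west | 0.20 M | 0.20 M | 0.80 M | 10 mM | 0.50 mM (in portions, 4) | 1.1 mM | run made earlier; portions every 40 s |  |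
| flask | 0.20 M | 0.20 M | 0.800 M | 10 mM | 1.0 mM (in portions, 4) | 1.1 mM | the portions of racemization catalyst follow each other after 40 s, the first at the start | 4.0 h |

| run | time / h | left-handed substrate / % | left-handed product / % | right-handed product / % |
|---|---|---|---|---|
| south | 0.167 | 39.2 | 11.1 | 4.1 |
| south | 0.500 | 17.9 | 30.3 | 15.0 |
| south | 0.833 | 5.3 | 44.9 | 29.4 |
| south | 1.33 | 1.2 | 49.6 | 48.7 |
| south | 2.00 | 0 | 48.8 | 50.6 |
| south | 2.50 | 0 | 48.8 | 50.4 |
| south | 3.00 | 0 | 50.8 | 49.9 |
| south-east | 0.250 | 32.7 | 16.7 | 7.4 |
| south-east | 0.417 | 23.6 | 26.2 | 13.2 |
| south-east | 0.667 | 10.6 | 38.8 | 22.0 |
| south-east | 0.833 | 4.4 | 45.3 | 29.9 |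
| south-east | 1.33 | 0.1 | 50.2 | 47.8 |
| south-east | 2.00 | 0 | 50.3 | 49.9 |
| south-east | 3.00 | 0 | 49.9 | 50.0 |
| south-west | 0.667 | 11.2 | 40.3 | 22.0 |
| south-west | 1.33 | 0 | 50.0 | 49.1 |
| south-west | 2.00 | 0.6 | 49.9 | 50.3 |
| south-west | 2.50 | 0 | 50.3 | 50.7 |
| south-west | 3.00 | 0 | 50.1 | 50.5 |

(scatter of a reading: 0.5 percentage points)

- free catalyst is single-handed; left-handed substrate and right-handed substrate are mirror images of each other, charged as a racemate, each of them at the stated concentration
- solid reagent is a solid; its amount is given per volume of the solution
- at the start none of the solid reagent is in solution
- the reaction counts as stopped when no species that holds the left-handed substrate and right-handed substrate together changes by six tenths of a point or more over the second half of the time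

1. why nothing more happens at 4.0 h, or that something still does (for what has run out or reacted, a solid counts together with what of it has only dissolved) (all of the left-handed substrate has reacted / it is still moving / forward and back rates have come level / no working catalyst is left / the coupling partner has run out first)
2. conversion of left-handed substrate and right-handed substrate together at 4.0 h
3. amount of left-handed product at 4.0 h, in percent of the left-handed substrate and right-handed substrate together charged
4. amount of right-handed product at 4.0 h, in percent of the left-handed substrate and right-handed substrate together charged

**Pace next.** The south run showed 0 % left-handed substrate at 2.00 h, and the flask has twice that time, so an error in the pace, free catalyst included, had room too.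

**What matters.** The number I needed well was whether substrate crosses over. In the south run, left-handed product ran ahead early, 11.1 % against 4.1 %, a read ratio of 2.71, which I took as a reading of the selectivity factor. It still ended level, at 50.8 % and 49.9 %. So I read no crossing over in that run, within a scatter of 0.5 percentage points on each reading.

**Spare impurity.** I therefore reckoned the spare impurity, the fraction of the impurity charge left once each racemization catalyst has taken one impurity. It is one minus the ratio of the two charges. The south, south-east and south-west runs stood at 33.3 %, 58.3 % and 54.5 %. The flask stands at 9.09 %, thinner than the south run. Zero is the crossing, but the one-to-one taking is my assumption, and these runs do not test it near zero. With a positive spare I committed to each substrate giving its own 50.0 %.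

**The forecast.** The forecast gave 100 % conversion, 50 % left-handed product and 50 % right-handed product, and its end was "all of the left-handed substrate has reacted". It held that each portion “should be scavenged on arrival”.

**The flask.** The flask gave 50.0 % left-handed product and 50.0 % right-handed product at 100 % conversion, and it stood still at 4.0 h for this reason: all of the left-handed substrate has reacted.

    coupling partner + free catalyst + left-handed substrate → free catalyst + left-handed product (k = 2300 M⁻² min⁻¹)
    coupling partner + free catalyst + right-handed substrate → free catalyst + right-handed product (k = 880 M⁻² min⁻¹)
    left-handed substrate + racemization catalyst ⇌ right-handed substrate + racemization catalyst, rate k3*[racemization catalyst]*[left-handed substrate] forward; the back reaction follows from the equilibrium constant (k = 290 M⁻¹ min⁻¹)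
    2 free catalyst ⇌ resting dimer, settled at all times (K = 80.0 M⁻¹)
    solid reagent ⇌ coupling partner, rate k5*(cs5 - [coupling partner]) while solid is left; crystals form when [coupling partner] > cs5 (solubility = 36.0 mM, k = 0.190 min⁻¹)
    racemization catalyst + impurity → spent catalyst (k = 1.70 × 10⁵ M⁻¹ min⁻¹)

**Thin margin.** This ending sat close to the edge: raising the racemization catalyst from 1.0 mM to 1.12 mM moved the left-handed product by 5 points. The spare of 9.09 % stood in the flask as 9.1 % of the impurity left at 4.00 h. For the neighbouring flask with 0.0019 M of impurity, the spare comes to 47.4 %, and that flask gave 50.0 % left-handed product with 47 % of its impurity left.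

All runs stem from a simulated flask with constants of no real substance.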